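**Retrosynthetic overview**

1. Target 21 ⇒ phenol 9 (ring A) + o-quinone methide 20 (ring B with the bridge carbon C-1′). This last C–C bond sets the (R) bridge carbon; a chiral phosphoric acid chooses the face of 20.
2. 20 ⇐ benzylic sulfide 18 ⇒ phenol 5 + sulfide 13. This is the key bond (ring B–C-1′), made by the [2,3] shift of an aryloxysulfonium ylide. C-1′ enters as a sulfur-stabilised carbanion, the reverse of the aldehyde carbon of the usual condensation, and the ring carbon, activated through O–S+, is the acceptor.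
3. 13 ⇒ lithiated thioanisole + 1-bromo-5-methylhexane (the same carbanionic carbon makes the C-1′–C-2′ bond).
4. 5 and 9 ⇒ phloroglucinol by Friedel–Crafts acylation and mono-C-prenylation; (R)-2-methylbutanoic acid brings the second stereocentre.
5. No ring is built: both benzene rings are bought as phloroglucinol.

Assumption: CIP analysis of the given SMILES gives (R) at C-2 of the 2-methylbutanoyl group and (R) at the bridge carbon; (R)-2-methylbutanoic acid and 1-bromo-5-methylhexane are taken as catalogue chemicals.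

**Route**

Step 1
Reactants: 1 phloroglucinol; 2 isobutyryl chloride
Product: 3 2-methyl-1-(2,4,6-trihydroxyphenyl)propan-1-one
Conditions: AlCl3 (4 equiv), PhNO2/CH2Cl2, 0 → 40 °C; ice/aq HCl
Reagents that add atoms: none
Why: Friedel–Crafts C-acylation of the strongly activated triol stops at mono-acylation because the hydrogen-bonded aryl ketone product is deactivated.

Step 2
Reactants: 3 2-methyl-1-(2,4,6-trihydroxyphenyl)propan-1-one; 4 prenyl bromide
Product: 5 2-methyl-1-[2,4,6-trihydroxy-3-(3-methylbut-2-en-1-yl)phenyl]propan-1-one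
Conditions: 4 (1.0 equiv), 10% aq KOH, 0 °C, 1 h; aq HCl
Reagents that add atoms: none
Why: SN2 C-alkylation of the ambident phloroglucinolate (a vinylogous 1,3-dione enolate) in water favours carbon over oxygen, and since both free ring positions are equivalent one equivalent of bromide gives the mono-C-prenyl compound as the main isolable product (modest yield, over-prenylated material removed by chromatography).

Step 3
Reactants: 6 (R)-2-methylbutanoic acid; 1 phloroglucinol
Product: 8 (2R)-2-methyl-1-(2,4,6-trihydroxyphenyl)butan-1-one, via (R)-2-methylbutanoyl chloride 7 (not isolated)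
Conditions: (COCl)2, cat. DMF, CH2Cl2, 0 °C → rt; then 1, AlCl3 (4 equiv), PhNO2/CH2Cl2, 0 °C → rt; ice/aq HCl
Reagents that add atoms: none
Why: Acid chloride formation followed by Friedel–Crafts acylation, in which the α-stereocentre comes unchanged from 6 because no base is present and the temperature is kept low (ee checked by chiral HPLC).

Step 4
Reactants: 8 (2R)-2-methyl-1-(2,4,6-trihydroxyphenyl)butan-1-one; 4 prenyl bromide
Product: 9 (2R)-2-methyl-1-[2,4,6-trihydroxy-3-(3-methylbut-2-en-1-yl)phenyl]butan-1-one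
Conditions: 4 (1.0 equiv), 10% aq KOH, 0 °C, 1 h; aq HCl
Reagents that add atoms: none
Why: The same phloroglucinolate C-alkylation (SN2) as in step 2, and the α-stereocentre survives because in base the ketone is part of a vinylogous carboxylate that does not enolise towards the side chain at 0 °C.

Step 5
Reactants: 10 thioanisole; 11 1-bromo-5-methylhexane
Product: 13 (6-methylheptyl)(phenyl)sulfane, via (phenylsulfanyl)methyllithium 12 (not isolated)
Conditions: n-BuLi, DABCO, THF, 0 °C; then 11, 0 °C → rt
Reagents that add atoms: none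
Why: Corey–Seebach-type alkylation in which the sulfur-stabilised carbanion displaces the primary bromide by SN2.

Step 6
Reactants: 13 (6-methylheptyl)(phenyl)sulfane; 5 2-methyl-1-[2,4,6-trihydroxy-3-(3-methylbut-2-en-1-yl)phenyl]propan-1-one
Product: 18 2-methyl-1-{2,4,6-trihydroxy-3-(3-methylbut-2-en-1-yl)-5-[6-methyl-1-(phenylsulfanyl)heptyl]phenyl}propan-1-one (racemic), via succinimidosulfonium chloride 14 (not isolated), via aryloxysulfonium chloride 15 (not isolated), via sulfonium ylide 16 (not isolated), via cyclohexadienone 17 (not isolated)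
Conditions: NCS (1.0 equiv), CH2Cl2, −40 °C; then 5, −78 °C; then Et3N, −78 → 0 °C
Reagents that add atoms: none
Why: Gassman ortho-alkylation, in which the phenol oxygen displaces succinimide at S+, Et3N forms the ylide, its carbanion carbon bonds to the only free ring carbon in a [2,3]-sigmatropic shift that breaks the O–S bond, and the dienone re-aromatises; the C–S stereocentre forms racemic and is erased in step 7.

Step 7
Reactants: 18 2-methyl-1-{2,4,6-trihydroxy-3-(3-methylbut-2-en-1-yl)-5-[6-methyl-1-(phenylsulfanyl)heptyl]phenyl}propan-1-one; 9 (2R)-2-methyl-1-[2,4,6-trihydroxy-3-(3-methylbut-2-en-1-yl)phenyl]butan-1-one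
Product: 21 (2R)-1-{2,4,6-trihydroxy-3-[(1R)-1-{2,4,6-trihydroxy-3-(3-methylbut-2-en-1-yl)-5-(2-methylpropanoyl)phenyl}-6-methylheptyl]-5-(3-methylbut-2-en-1-yl)phenyl}-2-methylbutan-1-one (target CNP0279787.1), via sulfonium triflate 19 (not isolated), via o-quinone methide 20 (not isolated)
Conditions: MeOTf (1.0 equiv), 4 Å MS, CH2Cl2, −20 °C; then PhMe, 9 (1.2 equiv), (R)-TRIP (10 mol %; 3,3′-bis(2,4,6-triisopropylphenyl)-BINOL hydrogen phosphate), solid Na2CO3, −60 → −30 °C; pH 5 buffer quench
Reagents that add atoms: none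
Why: Proposed new method: S-methylation turns the sulfide into a sulfonium leaving group as MeOTf does with thioglycosides, the chiral phosphate (regenerated by Na2CO3) pairs with the sulfonium ion and removes the ortho-phenol proton so that thioanisole leaves and o-quinone methide 20 is formed bound to the acid, and the acid then holds 20 (P–OH···O=C) and phenol 9 (P=O···H–O) so that the free ring carbon of 9 adds to one face of the alkylidene and sets the (R) bridge carbon (closest known type: chiral-phosphoric-acid-catalysed Friedel–Crafts addition of phenols to in situ o-quinone methides, combined with chiral-anion phase transfer; the acid antipode that gives (R) is fixed by the first analytical run).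

**Compound list**

1 | phloroglucinol (benzene-1,3,5-triol) | Oc1cc(O)cc(O)c1 | starting material
2 | isobutyryl chloride | CC(C)C(=O)Cl | starting material
3 | 2-methyl-1-(2,4,6-trihydroxyphenyl)propan-1-one | CC(C)C(=O)c1c(O)cc(O)cc1O | intermediate
4 | prenyl bromide (1-bromo-3-methylbut-2-ene) | CC(C)=CCBr | starting material
5 | 2-methyl-1-[2,4,6-trihydroxy-3-(3-methylbut-2-en-1-yl)phenyl]propan-1-one | CC(C)C(=O)c1c(O)cc(O)c(CC=C(C)C)c1O | intermediate
6 | (R)-2-methylbutanoic acid | CC[C@@H](C)C(=O)O | starting material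
7 | (R)-2-methylbutanoyl chloride | CC[C@@H](C)C(=O)Cl | intermediate
8 | (2R)-2-methyl-1-(2,4,6-trihydroxyphenyl)butan-1-one | CC[C@@H](C)C(=O)c1c(O)cc(O)cc1O | intermediate
9 | (2R)-2-methyl-1-[2,4,6-trihydroxy-3-(3-methylbut-2-en-1-yl)phenyl]butan-1-one | CC[C@@H](C)C(=O)c1c(O)cc(O)c(CC=C(C)C)c1O | intermediate
10 | thioanisole | CSc1ccccc1 | starting material
11 | 1-bromo-5-methylhexane | CC(C)CCCCBr | starting material
12 | (phenylsulfanyl)methyllithium | [Li]CSc1ccccc1 | intermediate
13 | (6-methylheptyl)(phenyl)sulfane | CC(C)CCCCCSc1ccccc1 | intermediate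
14 | (2,5-dioxopyrrolidin-1-yl)(6-methylheptyl)(phenyl)sulfonium chloride | CC(C)CCCCC[S+](c1ccccc1)N1C(=O)CCC1=O.[Cl-] | intermediate
15 | [3,5-dihydroxy-4-(2-methylpropanoyl)-2-(3-methylbut-2-en-1-yl)phenoxy](6-methylheptyl)(phenyl)sulfonium chloride | CC(C)C(=O)c1c(O)cc(O[S+](CCCCCC(C)C)c2ccccc2)c(CC=C(C)C)c1O.[Cl-] | intermediate
16 | sulfonium ylide of 15 (carbanion at C-1 of the 6-methylheptyl group) | CC(C)C(=O)c1c(O)cc(O[S+]([CH-]CCCCC(C)C)c2ccccc2)c(CC=C(C)C)c1O | intermediate
17 | 3,5-dihydroxy-4-(2-methylpropanoyl)-2-(3-methylbut-2-en-1-yl)-6-[6-methyl-1-(phenylsulfanyl)heptyl]cyclohexa-2,4-dien-1-one | CC(C)C(=O)C1=C(O)C(C(CCCCC(C)C)Sc2ccccc2)C(=O)C(CC=C(C)C)=C1O | intermediate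
18 | 2-methyl-1-{2,4,6-trihydroxy-3-(3-methylbut-2-en-1-yl)-5-[6-methyl-1-(phenylsulfanyl)heptyl]phenyl}propan-1-one (racemic) | CC(C)CCCCC(Sc1ccccc1)c1c(O)c(CC=C(C)C)c(O)c(C(=O)C(C)C)c1O | intermediate
19 | methyl(phenyl){6-methyl-1-[2,4,6-trihydroxy-3-(3-methylbut-2-en-1-yl)-5-(2-methylpropanoyl)phenyl]heptyl}sulfonium triflate | CC(C)CCCCC([S+](C)c1ccccc1)c1c(O)c(CC=C(C)C)c(O)c(C(=O)C(C)C)c1O.[O-]S(=O)(=O)C(F)(F)F | intermediate
20 | 3,5-dihydroxy-4-(2-methylpropanoyl)-2-(3-methylbut-2-en-1-yl)-6-(6-methylheptylidene)cyclohexa-2,4-dien-1-one (o-quinone methide, E favoured) | CC(C)CCCCC=C1C(=O)C(CC=C(C)C)=C(O)C(C(=O)C(C)C)=C1O | intermediate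
21 | (2R)-1-{2,4,6-trihydroxy-3-[(1R)-1-{2,4,6-trihydroxy-3-(3-methylbut-2-en-1-yl)-5-(2-methylpropanoyl)phenyl}-6-methylheptyl]-5-(3-methylbut-2-en-1-yl)phenyl}-2-methylbutan-1-one | CC[C@@H](C)C(=O)c1c(O)c(CC=C(C)C)c(O)c([C@H](CCCCC(C)C)c2c(O)c(CC=C(C)C)c(O)c(C(=O)C(C)C)c2O)c1O | target

**Step count and risks**

Total steps: 7. Longest linear sequence: 4 steps (1 → 3 → 5 → 18 → 21).

The three steps most likely to fail:

(a) The enantioselective arylation (step 7) is the least certain. The level and sense of induction with two polyphenolic partners cannot be predicted. A racemic background reaction through the free hydroxybenzyl cation is possible. Traces of TfOH could close the prenyl groups to chromans, and MeOTf could O-methylate a phenol. The product must also be kept away from base and heat, because the bridge can scramble by retro-addition through 20. Fallback: set out from 18 and 9 and run the same coupling without the chiral acid (MeOTf, then diphenyl phosphate and Na2CO3). This gives a 1:1 mixture of 21 and its bridge epimer, (2R)-1-{2,4,6-trihydroxy-3-[(1S)-1-{2,4,6-trihydroxy-3-(3-methylbut-2-en-1-yl)-5-(2-methylpropanoyl)phenyl}-6-methylheptyl]-5-(3-methylbut-2-en-1-yl)phenyl}-2-methylbutan-1-one F2. The two are diastereomers because of the (R)-acyl centre and are separated by preparative chiral-phase SFC, with the bridge configuration assigned by ECD against calculation or by X-ray. The route is rejoined at 21.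

(b) The sulfonium rearrangement (step 6) may be diverted. The very nucleophilic ring carbon of 5 can attack sulfur directly and give a C-sulfonium ylide, as 1,3-diones do, and a sulfonium formed on the hydroxyl between acyl and prenyl cannot rearrange productively. Pummerer chlorination of 13 is less harmful, since the resulting thionium ion alkylates the same ring carbon and also gives 18. Fallback: set out from 5 and condense it with 6-methylheptanal and sodium p-toluenesulfinate (HCO2H/H2O, rt) to the benzylic sulfone 2-methyl-1-{2,4,6-trihydroxy-3-(3-methylbut-2-en-1-yl)-5-[6-methyl-1-(4-methylbenzenesulfonyl)heptyl]phenyl}propan-1-one F1. Under solid Na2CO3 and the chiral acid (or a cinchona squaramide), F1 loses sulfinate and rejoins the route at 20.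

(c) The Friedel–Crafts acylation with the α-branched chiral acid chloride (step 3) may erode the ee through enolisation or ketene formation under AlCl3. Fallback: set out from 1 and 6. Protect 1 (MOMCl, i-Pr2NEt) as 1,3,5-tris(methoxymethoxy)benzene F3 and lithiate it (n-BuLi, THF, 0 °C) to [2,4,6-tris(methoxymethoxy)phenyl]lithium F4. Add this at −78 °C to (R)-N-methoxy-N,2-dimethylbutanamide F5, made from 6 via 7 and MeNHOMe·HCl, to give (2R)-2-methyl-1-[2,4,6-tris(methoxymethoxy)phenyl]butan-1-one F6. Cleave the MOM groups (HCl, MeOH, 40 °C) and rejoin the route at 8.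

**Further compounds**

F1 | step 6 | 2-methyl-1-{2,4,6-trihydroxy-3-(3-methylbut-2-en-1-yl)-5-[6-methyl-1-(4-methylbenzenesulfonyl)heptyl]phenyl}propan-1-one | CC(C)CCCCC(c1c(O)c(CC=C(C)C)c(O)c(C(=O)C(C)C)c1O)S(=O)(=O)c1ccc(C)cc1
F2 | step 7 | (2R)-1-{2,4,6-trihydroxy-3-[(1S)-1-{2,4,6-trihydroxy-3-(3-methylbut-2-en-1-yl)-5-(2-methylpropanoyl)phenyl}-6-methylheptyl]-5-(3-methylbut-2-en-1-yl)phenyl}-2-methylbutan-1-one | CC[C@@H](C)C(=O)c1c(O)c(CC=C(C)C)c(O)c([C@@H](CCCCC(C)C)c2c(O)c(CC=C(C)C)c(O)c(C(=O)C(C)C)c2O)c1O
F3 | step 3 | 1,3,5-tris(methoxymethoxy)benzene | COCOc1cc(OCOC)cc(OCOC)c1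
F4 | step 3 | [2,4,6-tris(methoxymethoxy)phenyl]lithium | [Li]c1c(OCOC)cc(OCOC)cc1OCOC
F5 | step 3 | (R)-N-methoxy-N,2-dimethylbutanamide | CC[C@@H](C)C(=O)N(C)OC
F6 | step 3 | (2R)-2-methyl-1-[2,4,6-tris(methoxymethoxy)phenyl]butan-1-one | CC[C@@H](C)C(=O)c1c(OCOC)cc(OCOC)cc1OCOC
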